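Ash is a slow flask: after 40.0 h at 55 °C it reads 23% left-handed product. The next flask gets 3.0 h and the candidates differ in temperature, so you have to decide how much heat.

| flask | left-handed substrate | right-handed substrate | reagent | free catalyst | temperature | remark | time |
|---|---|---|---|---|---|---|---|
| ash | 0.40 M | 0.40 M | 0.40 M | 4 mM | 55 °C | run made earlier |  |
| cedar | 0.40 M | 0.40 M | 1.6 M | 4 mM | 98 °C | run made earlier |  |
| eta | 0.40 M | 0.40 M | 0.800 M | 4.0 mM | 110 °C |  | 3.0 h |
| zeta | 0.40 M | 0.40 M | 0.800 M | 4.0 mM | 135 °C |  | 3.0 h |
| gamma | 0.40 M | 0.40 M | 0.800 M | 4.0 mM | 85 °C |  | 3.0 h |
| alpha | 0.40 M | 0.40 M | 0.800 M | 4.0 mM | 60 °C |  | 3.0 h |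

- ash (time / h: left-handed product / %, left-handed substrate / %): 5.00: 1, 45; 10.0: 6, 41; 15.0: 11, 38; 20.0: 12, 38; 25.0: 16, 36; 30.0: 13, 34; 40.0: 23, 30
- cedar (time / h: left-handed product / %, left-handed substrate / %): 0.667: 24, 30; 1.33: 38, 18; 2.00: 42, 7; 2.50: 46, 6; 4.00: 51, 2; 5.00: 48, 3

(each reading ± 2 percentage points)

- the flask with the highest amount of left-handed product, in percent of the left-handed substrate and right-handed substrate together charged ("all alike" if they lie within 1.5 percentage points) (eta / zeta / gamma / alpha / all alike)
- final left-handed product, as a percentage of the left-handed substrate and right-handed substrate together charged, in eta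
- final left-handed product, as a percentage of the left-handed substrate and right-handed substrate together charged, in zeta
- final left-handed product, as a percentage of the left-handed substrate and right-handed substrate together charged, in gamma
- final left-handed product, as a percentage of the left-handed substrate and right-handed substrate together charged, in alpha

- free catalyst is single-handed; left-handed substrate and right-handed substrate are mirror images of each other, charged as a racemate, each of them at the stated concentration

Look for what stays still. Add left-handed substrate and left-handed product in the last reading of each run. Ash gives 53.0% of the charge and cedar gives 51.0%, and the scatter of such a sum is 2.8 percentage points. So freeze the left-handed sum, substrate plus product of that hand as a fraction of both substrates charged, at 50.0%. Left-handed product is then this sum minus the left-handed substrate still there.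

Now you need a clock for that substrate. Freeze the reagent too, at its mid-run level as a fraction of both substrates charged, and treat the loss of left-handed substrate as pseudo-first-order. My rate per unit of that fraction reads 0.0332 /h in ash and 0.424 /h in cedar. Spread that rise evenly over the degrees, and eta at 110 °C gets 0.864 /h.

So I reckon that eta keeps 7.15% left-handed substrate after 3.0 h, and I commit to 42.8% product there. Gamma, reckoned the same way, keeps 32.1%, more than eta, and alpha is colder still. Zeta reckons to 50.0%, a gain of 7.2 points over eta. But eta at 110 °C already lies above cedar's 98 °C, zeta at 135 °C lies further above it, and no reading tests the sum above cedar's temperature. So charge eta, and hold zeta's figure open until both left-handed species have been read in it.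

The forecast named zeta, with 49% there, 43% in eta, 24% in gamma and 6.5% in alpha, and it read cedar as showing “no visible racemisation or product loss”.

The flask with the most product is eta: eta 41.9%, zeta 36.6%, gamma 23.8%, alpha 5.89%.

    free catalyst + left-handed substrate ⇌ catalyst intermediate A (K = 1.20 /M, k = 2.90 /M/s, Ea = 75.0 kJ/mol, ΔH = −32.0 kJ/mol)
    free catalyst + right-handed substrate ⇌ catalyst intermediate B (K = 1.40 /M, k = 0.990 /M/s, Ea = 54.0 kJ/mol, ΔH = −36.0 kJ/mol)
    reagent + catalyst intermediate A → free catalyst + left-handed product (k = 0.130 /M/s, Ea = 70.0 kJ/mol)
    reagent + catalyst intermediate B → free catalyst + right-handed product (k = 0.00760 /M/s, Ea = 71.0 kJ/mol)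
    left-handed product ⇌ right-handed product (k = 5.30 × 10⁻⁶ /s, Ea = 125 kJ/mol)
    (constants at 110 °C)

Zeta holds 25.2% right-handed product after 3.00 h. Put the left-handed sum to it. Eta's sum stands at 48.5%, but zeta's stands at 37.2%, short of 50.0% by 13 points. Right-handed product exceeds what right-handed substrate lost by 13 points, about the same amount.

Read eta at 5.0 h instead. My clock leaves 1.96% left-handed substrate in that eta, so the frozen sum gives 48.0% left-handed product. The computed flask gives 45.0%, beside 12.4% right-handed product.

(The runs were generated by integration for substances that don't exist, and the scatter is random.)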